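**Retrosynthetic overview**
- The target is the meso 2,5-cis-diaryl-3,4-cis-diaroyl oxolane (2,3-trans, 4,5-trans), formally two isoliquiritigenin units joined α–α' with one water oxygen bridging the two benzylic carbons.
- Last ring: the oxolane, made by oxidative (anodic) insertion of a water oxygen into the aryl-bearing C–C bond of a cis,trans,cis cyclobutane, which forms C2–O and C5–O.
- First ring: that cyclobutane (the syn head-to-head chalcone dimer), made by an intramolecular [2+2] photocycloaddition that forms the C3–C4 bond with the aroyl groups cis.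
- The two chalcone arms are held head-to-head by an o-xylylene strap on the ring B oxygens, and are built by a double Claisen–Schmidt condensation on a strapped dialdehyde.
- The strap and the four benzyl ethers on ring A are all benzyl-type and come off in one final hydrogenolysis.

Assumption: the descriptors (2R,3R,4S,5S) describe a meso compound (mirror plane through the ring oxygen and the C3–C4 midpoint), so the target is achiral, "single enantiomer" is read as "this single diastereomer", and only relative configuration is controlled.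

**Step 1**
Reactants: 1 1,2-bis(bromomethyl)benzene; 2 4-hydroxybenzaldehyde (2.2 equiv)
Product: 3 4,4'-[1,2-phenylenebis(methyleneoxy)]dibenzaldehyde
Conditions: K2CO3, DMF, 60 °C
Reagents that add atoms: none
Why: Double Williamson ether synthesis (SN2 of the phenoxide on a primary benzylic bromide), with no stereocentre formed.

**Step 2**
Reactants: 3 4,4'-[1,2-phenylenebis(methyleneoxy)]dibenzaldehyde; 4 1-[2,4-bis(benzyloxy)phenyl]ethan-1-one (2.1 equiv)
Product: 5 (2E,2'E)-3,3'-[1,2-phenylenebis(methyleneoxy-4,1-phenylene)]bis{1-[2,4-bis(benzyloxy)phenyl]prop-2-en-1-one}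
Conditions: KOH (50% aq), EtOH/THF, rt
Reagents that add atoms: none
Why: Double Claisen–Schmidt aldol condensation of a non-enolisable aryl aldehyde with a fully O-protected acetophenone, the E1cB dehydration giving the (E)-enones and all ethers being base-stable.

**Step 3**
Reactants: 5 strapped bis-chalcone
Product: 6 strapped syn head-to-head cyclobutane: [(1R,2S,3R,4S)-3,4-diarylcyclobutane-1,2-diyl]bis{[2,4-bis(benzyloxy)phenyl]methanone}, the two cis aryl groups being 1,4-phenylene rings joined para-O to para-O by the 1,2-phenylenebis(methylene) strap; aroyl groups cis to each other and trans to the aryl groups; meso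
Conditions: [Ir(dF(CF3)ppy)2(dtbbpy)]PF6 (1 mol%), 450 nm LEDs, degassed CH2Cl2 (2 mM), rt
Reagents that add atoms: none
Why: Intramolecular triplet-sensitised (energy-transfer) enone [2+2] photocycloaddition: the o-xylylene strap can bridge only aryl groups that are cis on a cyclobutane and holds the two (E)-enone arms parallel and head-to-head, so the α–α' bond (C3–C4 of the target) forms with the aroyl groups cis, while each aroyl carbon closes trans to its neighbouring aryl (least hindered closure of the 1,4-biradical), which sets the C3/C4 relationship; the saturated product ketones lie above the sensitiser in triplet energy and are not excited.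

**Step 4**
Reactants: 6 strapped syn head-to-head cyclobutane
Product: 7 strapped oxolane: [(2R,3R,4S,5S)-2,5-diaryloxolane-3,4-diyl]bis{[2,4-bis(benzyloxy)phenyl]methanone}, the two cis 2,5-(1,4-phenylene) groups still joined para-O to para-O by the 1,2-phenylenebis(methylene) strap; aryl groups trans to the neighbouring aroyl groups; meso
Conditions: graphite anode, Pt cathode, undivided cell, constant current (2.3 F/mol), (4-BrC6H4)3N (20 mol%), LiClO4 (0.1 M), MeCN/CH2Cl2/H2O 7:2:1, rt
Reagents that add atoms: water, O
Why: Proposed new method: the anodically generated aminium mediator removes one electron from the cofacial cis-1,2-bis(4-alkoxyphenyl)cyclobutane unit (the acylated ring A ethers and product 7 are expected to be harder to oxidise and have no fast follow-up reaction), the strained C–C bond between the two aryl-bearing carbons breaks to a distonic benzylic cation/benzylic radical, water captures the cation, the radical is oxidised to a second 4-alkoxybenzylic cation and the new hydroxyl closes on it to the oxolane, each C–O bond forming on the face away from the neighbouring aroyl group (and correctable by re-ionisation of the 4-alkoxybenzylic ether) while the strap allows only 2,5-cis aryls, so C2 and C5 are set trans to the untouched cis C3/C4 aroyl pair under neutral, non-enolising conditions; the closest known reactions are the oxidative ring-opening 1,3-dioxygenation of arylcyclopropanes, the aminium-salt-induced cleavage of dianisylcyclobutane radical cations and the anodic dimerisation–hydration of 4-methoxystyrenes to 2,5-diaryloxolanes.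

**Step 5**
Reactants: 7 strapped oxolane
Product: 8 [(2R,3R,4S,5S)-2,5-bis(4-hydroxyphenyl)oxolane-3,4-diyl]bis[(2,4-dihydroxyphenyl)methanone] (target, meso)
Conditions: H2 (1 atm), 10% Pd/C, EtOAc/MeOH 1:1, rt, monitored
Reagents that add atoms: none
Why: Catalytic hydrogenolysis of the six aryl benzyl-type ether bonds (four benzyl groups and both ends of the strap) is much faster than cleavage of the dialkyl-type benzylic C–O bonds of the oxolane or reduction of the hydrogen-bonded 2-hydroxyaryl ketones, and the neutral medium leaves all four stereocentres untouched.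

**Compound list**
1 | 1,2-bis(bromomethyl)benzene | BrCc1ccccc1CBr | starting material
2 | 4-hydroxybenzaldehyde | O=Cc1ccc(O)cc1 | starting material
3 | 4,4'-[1,2-phenylenebis(methyleneoxy)]dibenzaldehyde | O=Cc1ccc(OCc2ccccc2COc2ccc(C=O)cc2)cc1 | intermediate
4 | 1-[2,4-bis(benzyloxy)phenyl]ethan-1-one | CC(=O)c1ccc(OCc2ccccc2)cc1OCc1ccccc1 | starting material
5 | (2E,2'E)-3,3'-[1,2-phenylenebis(methyleneoxy-4,1-phenylene)]bis{1-[2,4-bis(benzyloxy)phenyl]prop-2-en-1-one} | O=C(/C=C/c1ccc(OCc2ccccc2COc2ccc(/C=C/C(=O)c3ccc(OCc4ccccc4)cc3OCc3ccccc3)cc2)cc1)c1ccc(OCc2ccccc2)cc1OCc1ccccc1 | intermediate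
6 | strapped meso cyclobutane, r-1,c-2-bis[2,4-bis(benzyloxy)benzoyl]-t-3,t-4-di(1,4-phenylene) bridged by O-CH2-C6H4-CH2-O | O=C(c1ccc(OCc2ccccc2)cc1OCc1ccccc1)[C@@H]1[C@H](C(=O)c2ccc(OCc3ccccc3)cc2OCc2ccccc2)[C@H]2c3ccc(OCc4ccccc4COc4ccc(cc4)[C@@H]12)cc3 | intermediate
7 | strapped meso oxolane, (2R,3R,4S,5S) core, 3,4-bis[2,4-bis(benzyloxy)benzoyl], 2,5-di(1,4-phenylene) bridged by O-CH2-C6H4-CH2-O | O=C(c1ccc(OCc2ccccc2)cc1OCc1ccccc1)[C@@H]1[C@H](C(=O)c2ccc(OCc3ccccc3)cc2OCc2ccccc2)[C@@H]2O[C@H]1c1ccc(OCc3ccccc3COc3ccc2cc3)cc1 | intermediate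
8 | [(2R,3R,4S,5S)-2,5-bis(4-hydroxyphenyl)oxolane-3,4-diyl]bis[(2,4-dihydroxyphenyl)methanone] | O=C(c1ccc(O)cc1O)[C@@H]1[C@H](C(=O)c2ccc(O)cc2O)[C@@H](c2ccc(O)cc2)O[C@H]1c1ccc(O)cc1 | target

**Step count and risks**
Total steps: 5. Longest linear sequence: 5 (1 → 3 → 5 → 6 → 7 → 8).

The three steps most likely to fail:

1. Step 4 (the proposed new ring expansion). The radical cation may instead revert fully to 5, or the benzylic cation may lose a proton. The fallback uses known oxidative phenol coupling, sets out from 4 (with 2) and comes back at 8. Claisen–Schmidt condensation of 4 with 2 (KOH, EtOH, 40 °C) gives (E)-1-[2,4-bis(benzyloxy)phenyl]-3-(4-hydroxyphenyl)prop-2-en-1-one F1. One-electron oxidation of F1 with Ag2O in acetone/water couples two phenoxyl radicals at the carbon next to the carbonyl, the 8–8' mode known for 4-hydroxycinnamoyl compounds. Water adds to one quinone methide and the resulting benzylic alcohol closes on the other, giving the tetrabenzyl ether [(2R,3R,4S,5S)-2,5-bis(4-hydroxyphenyl)oxolane-3,4-diyl]bis{[2,4-bis(benzyloxy)phenyl]methanone} F2. This route is less selective, and F2 must be separated by chromatography from 8–5' products and from the racemic diastereomer. Hydrogenolysis under the conditions of step 5 then gives 8.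

2. Step 3 (photocycloaddition). E/Z isomerisation may dominate, or the aryl/aroyl trans relationship may be partly lost. The fallback bypasses the cyclobutane, sets out from 5 and comes back at 7. Compound 5 is oxidised directly at a graphite anode in the wet electrolyte of step 4, without mediator, at controlled potential and to partial conversion. Radical-cation coupling of the two strap-stacked 4-alkoxystyrene units at the carbons next to the carbonyls, water capture and closure then form the C3–C4 bond and the oxolane in one electrochemical operation. No new compound is made on the way.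

3. Step 5 (hydrogenolysis). Once the free 4-hydroxyphenyl groups appear, the oxolane C–O bonds or the ketones may be reduced. The fallback moves the hydrogenolysis ahead of oxolane formation and ends with a fluoride deprotection; it sets out from 6 and comes back at 8.
   - Hydrogenolysis of 6 (H2, Pd/C, EtOAc/MeOH), where no sensitive ring is present, gives the hexaphenol [(1R,2S,3R,4S)-3,4-bis(4-hydroxyphenyl)cyclobutane-1,2-diyl]bis[(2,4-dihydroxyphenyl)methanone] F3.
   - TBSCl (4.4 equiv)/imidazole in DMF silylates the four non-chelated phenols to the tetrakis(tert-butyldimethylsilyl) ether F4, the two hydrogen-bonded 2-hydroxyls staying free.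
   - Anodic ring expansion as in step 4 gives the tetrakis(tert-butyldimethylsilyl) ether of the target F5, with C2 and C5 now set only by attack anti to the aroyl groups and by equilibration.
   - Bu4NF/AcOH in THF at 0 °C gives 8.

**Further compounds**
F1 | step 4 | (E)-1-[2,4-bis(benzyloxy)phenyl]-3-(4-hydroxyphenyl)prop-2-en-1-one | O=C(/C=C/c1ccc(O)cc1)c1ccc(OCc2ccccc2)cc1OCc1ccccc1
F2 | step 4 | [(2R,3R,4S,5S)-2,5-bis(4-hydroxyphenyl)oxolane-3,4-diyl]bis{[2,4-bis(benzyloxy)phenyl]methanone} | O=C(c1ccc(OCc2ccccc2)cc1OCc1ccccc1)[C@@H]1[C@H](C(=O)c2ccc(OCc3ccccc3)cc2OCc2ccccc2)[C@@H](c2ccc(O)cc2)O[C@H]1c1ccc(O)cc1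
F0 | step 3 | none | none
F3 | step 5 | [(1R,2S,3R,4S)-3,4-bis(4-hydroxyphenyl)cyclobutane-1,2-diyl]bis[(2,4-dihydroxyphenyl)methanone] | O=C(c1ccc(O)cc1O)[C@@H]1[C@H](C(=O)c2ccc(O)cc2O)[C@@H](c2ccc(O)cc2)[C@H]1c1ccc(O)cc1
F4 | step 5 | [(1R,2S,3R,4S)-3,4-bis(4-{[tert-butyl(dimethyl)silyl]oxy}phenyl)cyclobutane-1,2-diyl]bis[(4-{[tert-butyl(dimethyl)silyl]oxy}-2-hydroxyphenyl)methanone] | O=C(c1ccc(O[Si](C)(C)C(C)(C)C)cc1O)[C@@H]1[C@H](C(=O)c2ccc(O[Si](C)(C)C(C)(C)C)cc2O)[C@@H](c2ccc(O[Si](C)(C)C(C)(C)C)cc2)[C@H]1c1ccc(O[Si](C)(C)C(C)(C)C)cc1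
F5 | step 5 | [(2R,3R,4S,5S)-2,5-bis(4-{[tert-butyl(dimethyl)silyl]oxy}phenyl)oxolane-3,4-diyl]bis[(4-{[tert-butyl(dimethyl)silyl]oxy}-2-hydroxyphenyl)methanone] | O=C(c1ccc(O[Si](C)(C)C(C)(C)C)cc1O)[C@@H]1[C@H](C(=O)c2ccc(O[Si](C)(C)C(C)(C)C)cc2O)[C@@H](c2ccc(O[Si](C)(C)C(C)(C)C)cc2)O[C@H]1c1ccc(O[Si](C)(C)C(C)(C)C)cc1
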